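(The data stem from a simulated flask with made-up constants.)

In the south-east run Qa lost and Qe gained stay equal within the scatter: that run ends at 70% Qe and 30% Qa, together 100% of the Qa charged. So Qe slows in that run with Qa left over.

| flask | Qa | Qb | Qc | remark |
|---|---|---|---|---|
| south-east | 0.067 M | 0.095 M | 0.10 mM | run made earlier |
| north-west | 0.15 M | 0.095 M | 0.10 mM | run made earlier |
| south-west | 0.10 M | 0.095 M | 0.20 mM | run made earlier |
| flask | 0.10 M | 0.0950 M | 0.10 mM |  |

- south-east (time / h: Qe / %, Qa / %): 2.00: 17, 82; 3.00: 26, 75; 4.00: 32, 65; 6.00: 44, 58; 10.0: 59, 40; 15.0: 64, 32; 25.0: 70, 30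
- north-west (time / h: Qe / %, Qa / %): 1.33: 8, 93; 4.00: 15, 85; 6.00: 22, 78; 10.0: 31, 70; 15.0: 34, 65; 20.0: 35, 66; 25.0: 35, 63
- south-west (time / h: Qe / %, Qa / %): 2.00: 29, 78; 4.00: 41, 53; 6.00: 55, 42; 12.0: 64, 34; 25.0: 68, 35

(scatter of a reading: 2 percentage points)

- the analysis behind the earlier runs scatters by 2 percentage points, standard deviation
- no earlier run changes the charge of Qb; that part of a forecast is a guess

- apparent order in Qb when 30% of the Qa are converted (percent change of the rate of making Qe for one percent more Qb charged)
- apparent order in Qc when 30% of the Qa are converted (percent change of the rate of making Qe for one percent more Qc charged)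

At 0.10 mM Qc, the last [Qe] over the [Qb] charged averages 52.3% across the south-east and north-west runs. Call this the Qb yield, the Qe finally obtained per Qb charged. In the south-west run, with twice the Qc, the yield reads 71.6%.

In logarithms, the yield therefore goes with Qc to the power 0.452. My own reckoning adds this power to a first power of Qc, supposing that more Qc also keeps more Qb standing at 30% conversion. That gives 1.45 for the flask. No run changes Qb, so I can only guess that its order is near one.

The forecast gives 1 for Qb and 1.6 for Qc, a little higher than my figure, on these grounds: “the catalyst is dying or being inhibited”.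

The flask gives 1.1 for Qb and 1.4 for Qc, so the forecast is right within its margins.

    Qb + Qc → Qf (k = 2400 M⁻¹ h⁻¹)
    Qa + Qf → Qg (k = 2300 M⁻¹ h⁻¹)
    Qg → Qc + Qe (k = 200 h⁻¹)
    Qb → Qd (k = 0.100 h⁻¹)

At 4.17 h the flask uses Qb in Qb + Qc → Qf at 1.1 times the rate of Qb → Qd, so at that moment 53.4% of the Qb being used goes to Qf. By 20.0 h Qb, the limiting reagent, is down to 0.426% of its charge in the flask with 49.4% of the Qa left; on the flask's charge the Qb yield of 52.3% read from the runs means 49.7% Qe, and the flask holds 50.6% Qe beside 0.0440 M of Qd.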